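**Strategy.** The five-membered enone ring (C1, C2, C3, C3a, C7a of the indenone) is made by deleting one atom from a six-membered benzo-fused thiopyranone S,S-dioxide in which SO2 sits between the future C2 and C3. A late Ramberg–Bäcklund reaction contracts this ring and creates the tetrasubstituted C2=C3 double bond next to C1=O in one operation. It exploits the fact that C2 lies between carbonyl and sulfonyl (easy chlorination) and C3 is benzylic (easy deprotonation). The precursor already carries the guaiazulenyl group, attached at C2 by rhodium carbenoid C–H insertion into guaiazulene, and the 1,2,3,4-substituted benzene ring, set by ortho-lithiation of 3-bromo-4-methylbenzoic acid.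

Key step: step 9

Remark on the chemistry: 3-bromo-4-methylbenzoic acid and guaiazulene are taken as commercial. All stereocentres of the intermediates should form without control (racemates or diastereomer mixtures) and are written without descriptors. All are destroyed in step 9, and the target is achiral.

Step 1
Reactants: 1 3-bromo-4-methylbenzoic acid
Product: 2 4-bromo-3,5-dimethyl-2-benzofuran-1(3H)-one
Conditions: lithium 2,2,6,6-tetramethylpiperidide (LiTMP, 2.2 equiv), THF, −50 °C; MeCHO, −50 to 0 °C; 2 M HCl, 25 °C
Reagents that add atoms: acetaldehyde, CC=O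
Why: The ring C–H flanked by carboxylate and bromine is the kinetically most acidic, so directed ortho-metalation should give the 2-lithio-3-bromobenzoate below the temperature of LiBr loss, and addition to acetaldehyde followed by acid lactonisation should give the phthalide with a racemic new stereocentre.

Step 2
Reactants: 2 4-bromo-3,5-dimethyl-2-benzofuran-1(3H)-one
Product: 3 methyl 3,5-dimethyl-1-oxo-1,3-dihydro-2-benzofuran-4-carboxylate
Conditions: Pd(OAc)2 (5 mol%), Xantphos (6 mol%), CO (5 bar), Et3N, MeOH–DMF, 100 °C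
Reagents that add atoms: carbon monoxide, [C-]#[O+]; methanol, CO
Why: Palladium-catalysed alkoxycarbonylation of the aryl bromide; the wide-bite-angle ligand should tolerate the two ortho substituents and the lactone is inert.

Step 3
Reactants: 3 methyl 3,5-dimethyl-1-oxo-1,3-dihydro-2-benzofuran-4-carboxylate
Product: 5 3,7-dimethyl-4-(2-methylpropanoyl)-2-benzofuran-1(3H)-one, via hydroxy keto ester 4 (not isolated)
Conditions: i-PrMgCl (1.05 equiv), THF, −78 °C; 1 M HCl; then TsOH·H2O (cat.), PhMe, 60 °C
Reagents that add atoms: isopropylmagnesium chloride, CC(C)[Mg]Cl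
Why: Chemoselective Grignard addition to the unhindered lactone carbonyl (the di-ortho-substituted methyl ester is shielded) should give the aryl isopropyl ketone and a free benzylic alcohol, which relactonises onto the neighbouring ester (translactonisation), so ketone and lactone change places without a new stereocentre.

Step 4
Reactants: 5 3,7-dimethyl-4-(2-methylpropanoyl)-2-benzofuran-1(3H)-one
Product: 6 methyl 2-(1-bromoethyl)-6-methyl-3-(2-methylpropanoyl)benzoate
Conditions: BBr3 (1.2 equiv), CH2Cl2, 0 to 25 °C; then MeOH, 0 °C; aqueous work-up; used crude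
Reagents that add atoms: boron tribromide, BrB(Br)Br; methanol, CO
Why: Lewis-acid cleavage of the lactone alkyl C–O bond with bromide delivery to the benzylic carbon, then methanolysis of the acyloxyborane, is the known lactone to bromo ester conversion; the stereocentre stays racemic.

Step 5
Reactants: 6 methyl 2-(1-bromoethyl)-6-methyl-3-(2-methylpropanoyl)benzoate
Product: 7 methyl 2-[1-(methanesulfonyl)ethyl]-6-methyl-3-(2-methylpropanoyl)benzoate
Conditions: MeSO2Na (1.5 equiv), n-Bu4NI (cat.), DMF, 25 °C
Reagents that add atoms: sodium methanesulfinate, CS(=O)[O-].[Na+]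
Why: SN2 S-alkylation of the sulfinate by the benzylic bromide should give the sulfone directly at its final oxidation level, so no oxidant is needed later.

Step 6
Reactants: 7 methyl 2-[1-(methanesulfonyl)ethyl]-6-methyl-3-(2-methylpropanoyl)benzoate
Product: 8 1,5-dimethyl-8-(2-methylpropanoyl)-1H-2-benzothiopyran-4(3H)-one 2,2-dioxide
Conditions: KOt-Bu (3 equiv), THF, 0 to 25 °C; 1 M HCl
Reagents that add atoms: none
Why: Intramolecular Claisen (Dieckmann-type) condensation of the α-sulfonyl methyl carbanion with the ester should close the six-membered β-keto sulfone by 6-exo-trig attack, the reversible aldol addition to the enolised isobutyryl ketone being drained by irreversible formation of the product enolate.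

Step 7
Reactants: 8 1,5-dimethyl-8-(2-methylpropanoyl)-1H-2-benzothiopyran-4(3H)-one 2,2-dioxide
Product: 9 3-diazo-1,5-dimethyl-8-(2-methylpropanoyl)-1H-2-benzothiopyran-4(3H)-one 2,2-dioxide
Conditions: 4-acetamidobenzenesulfonyl azide (1.2 equiv), Et3N, MeCN, 0 to 25 °C
Reagents that add atoms: 4-acetamidobenzenesulfonyl azide, CC(=O)Nc1ccc(cc1)S(=O)(=O)N=[N+]=[N-]
Why: Regitz diazo transfer to the only activated methylene, the one between C=O and SO2.

Step 8
Reactants: 9 3-diazo-1,5-dimethyl-8-(2-methylpropanoyl)-1H-2-benzothiopyran-4(3H)-one 2,2-dioxide; 10 guaiazulene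
Product: 11 3-[3,8-dimethyl-5-(propan-2-yl)azulen-1-yl]-1,5-dimethyl-8-(2-methylpropanoyl)-1H-2-benzothiopyran-4(3H)-one 2,2-dioxide
Conditions: Rh2(OAc)4 (2 mol%), CH2Cl2, 25 °C, slow addition of 9 to 10 (1.5 equiv)
Reagents that add atoms: none
Why: The electrophilic acceptor/acceptor rhodium carbenoid should be attacked by C3 of guaiazulene, the free and most nucleophilic position of its five-membered ring, and proton transfer gives the formal aromatic C–H insertion product (carbenoid Friedel–Crafts alkylation of electron-rich arenes); the new stereocentre is epimerisable and irrelevant.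

Step 9
Reactants: 11 3-[3,8-dimethyl-5-(propan-2-yl)azulen-1-yl]-1,5-dimethyl-8-(2-methylpropanoyl)-1H-2-benzothiopyran-4(3H)-one 2,2-dioxide
Product: 14 2-[3,8-dimethyl-5-(propan-2-yl)azulen-1-yl]-3,7-dimethyl-4-(2-methylpropanoyl)-1H-inden-1-one, via chloro sulfone 12 (not isolated), via episulfone 13 (not isolated)
Conditions: NCS (1.05 equiv), THF, −40 °C; then KOt-Bu (2.5 equiv), t-BuOH–THF, −40 to 20 °C
Reagents that add atoms: none
Why: Ramberg–Bäcklund reaction: the enolised C–H between C=O and SO2 (future C2) is chlorinated by NCS to 12, KOt-Bu then removes the benzylic α′-sulfonyl proton of the CH(Me) carbon (future C3), and this carbanion displaces chloride in a 1,3-elimination to the episulfone 13, which loses SO2 cheletropically to leave the C2=C3 double bond. The closest known reaction type is the Ramberg–Bäcklund ring contraction of cyclic α-halo sulfones to cyclopentenes and cyclopentenones. The five-membered carbocycle is closed by the 3-exo-tet C2–C3 bond formation inside the six-membered ring, and the SO2 bridge is then extruded. No stereocentre is formed, and both stereocentres of 11 are destroyed. The step needs chlorination only at the carbon between C=O and SO2 and deprotonation only at the CH(Me) carbon; the large acidity gap, the absence of any other α-sulfonyl hydrogen in 12 and the non-nucleophilic base (no acyl cleavage of the α-chloro-β-keto sulfone) should secure this.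

Compound list
1 | 3-bromo-4-methylbenzoic acid | Cc1ccc(C(=O)O)cc1Br | starting material
2 | 4-bromo-3,5-dimethyl-2-benzofuran-1(3H)-one (racemic) | CC1OC(=O)c2ccc(C)c(Br)c21 | intermediate
3 | methyl 3,5-dimethyl-1-oxo-1,3-dihydro-2-benzofuran-4-carboxylate (racemic) | CC1OC(=O)c2ccc(C)c(C(=O)OC)c21 | intermediate
4 | methyl 2-(1-hydroxyethyl)-6-methyl-3-(2-methylpropanoyl)benzoate (racemic, not isolated) | CC(O)c1c(C(=O)C(C)C)ccc(C)c1C(=O)OC | intermediate
5 | 3,7-dimethyl-4-(2-methylpropanoyl)-2-benzofuran-1(3H)-one (racemic) | CC1OC(=O)c2c(C)ccc(C(=O)C(C)C)c21 | intermediate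
6 | methyl 2-(1-bromoethyl)-6-methyl-3-(2-methylpropanoyl)benzoate (racemic) | CC(Br)c1c(C(=O)C(C)C)ccc(C)c1C(=O)OC | intermediate
7 | methyl 2-[1-(methanesulfonyl)ethyl]-6-methyl-3-(2-methylpropanoyl)benzoate (racemic) | CC(c1c(C(=O)C(C)C)ccc(C)c1C(=O)OC)S(C)(=O)=O | intermediate
8 | 1,5-dimethyl-8-(2-methylpropanoyl)-1H-2-benzothiopyran-4(3H)-one 2,2-dioxide (racemic) | CC1c2c(C(=O)C(C)C)ccc(C)c2C(=O)CS1(=O)=O | intermediate
9 | 3-diazo-1,5-dimethyl-8-(2-methylpropanoyl)-1H-2-benzothiopyran-4(3H)-one 2,2-dioxide (racemic) | CC1c2c(C(=O)C(C)C)ccc(C)c2C(=O)C(=[N+]=[N-])S1(=O)=O | intermediate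
10 | guaiazulene, 1,4-dimethyl-7-(propan-2-yl)azulene | c1cc(C)c2cc(C(C)C)ccc(C)c1-2 | starting material
11 | 3-[3,8-dimethyl-5-(propan-2-yl)azulen-1-yl]-1,5-dimethyl-8-(2-methylpropanoyl)-1H-2-benzothiopyran-4(3H)-one 2,2-dioxide (diastereomer mixture) | CC1c2c(C(=O)C(C)C)ccc(C)c2C(=O)C(c2cc(C)c3cc(C(C)C)ccc(C)c2-3)S1(=O)=O | intermediate
12 | 3-chloro-3-[3,8-dimethyl-5-(propan-2-yl)azulen-1-yl]-1,5-dimethyl-8-(2-methylpropanoyl)-1H-2-benzothiopyran-4(3H)-one 2,2-dioxide (not isolated) | CC1c2c(C(=O)C(C)C)ccc(C)c2C(=O)C(Cl)(c2cc(C)c3cc(C(C)C)ccc(C)c2-3)S1(=O)=O | intermediate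
13 | episulfone (thiirane 1,1-dioxide) bridging C2 and C3 of 2-[3,8-dimethyl-5-(propan-2-yl)azulen-1-yl]-3,7-dimethyl-4-(2-methylpropanoyl)indan-1-one (not isolated) | CC12c3c(C(=O)C(C)C)ccc(C)c3C(=O)C1(c1cc(C)c3cc(C(C)C)ccc(C)c1-3)S2(=O)=O | intermediate
14 | 2-[3,8-dimethyl-5-(propan-2-yl)azulen-1-yl]-3,7-dimethyl-4-(2-methylpropanoyl)-1H-inden-1-one | CC1=C(c2cc(C)c3cc(C(C)C)ccc(C)c2-3)C(=O)c2c(C)ccc(C(=O)C(C)C)c21 | target

Total step count: 9. Longest linear sequence: 9 steps (1 to 14); guaiazulene 10 enters in step 8.

Steps most likely to fail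

Step 9. The azulene ring may compete with the enol for the chlorinating agent, or the α-chloro-β-keto sulfone may undergo acyl cleavage or solvolysis faster than the 1,3-elimination. The fallback contracts the ring before the azulene is present and joins the two ring systems afterwards. It sets out from 8: bromination of the activated methylene with NBS (2.1 equiv) should give 3,3-dibromo-1,5-dimethyl-8-(2-methylpropanoyl)-1H-2-benzothiopyran-4(3H)-one 2,2-dioxide F1. KOt-Bu should then effect the Ramberg–Bäcklund contraction with retention of one bromine to give 2-bromo-3,7-dimethyl-4-(2-methylpropanoyl)-1H-inden-1-one F2. Direct C–H arylation of guaiazulene 10 at C3 with F2 (Pd(OAc)2, PCy3·HBF4, PivOH, K2CO3, DMA, 100 °C) comes back to the route at 14.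

Step 8. The carbenoid may add to the seven-membered ring of the azulene (cyclopropanation and ring enlargement) or dimerise instead of substituting C3. The fallback forms the bond to the azulene as part of the sulfone, before the ring is closed. It sets out from 6: S-alkylation of HOCH2SO2Na and base-induced loss of formaldehyde should give sodium 1-[2-(methoxycarbonyl)-3-methyl-6-(2-methylpropanoyl)phenyl]ethane-1-sulfinate F3. Separately, a Mannich reaction of guaiazulene 10 with N,N-dimethylmethyleneiminium iodide should give 1-[3,8-dimethyl-5-(propan-2-yl)azulen-1-yl]-N,N-dimethylmethanamine F4. Heating F3 with F4 in acetic acid (elimination–addition through the azulenylmethyl cation) should give the sulfone methyl 2-[1-({[3,8-dimethyl-5-(propan-2-yl)azulen-1-yl]methyl}sulfonyl)ethyl]-6-methyl-3-(2-methylpropanoyl)benzoate F5. Claisen ring closure of F5 with KOt-Bu, as in step 6, comes back to the route at 11.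

Step 5 (with step 4). The ortho ester carbonyl of 6 may displace the secondary benzylic bromide (relactonisation to 5 with loss of bromomethane) faster than the weakly nucleophilic sulfinate attacks. The fallback keeps the carboxylate as leaving group, uses a stronger sulfur nucleophile and adjusts the oxidation level afterwards. It sets out from 5: SN2 opening of the lactone at the benzylic carbon with NaSMe (DMF, 100 °C) should give 6-methyl-3-(2-methylpropanoyl)-2-[1-(methylsulfanyl)ethyl]benzoic acid F6. MeI/K2CO3 should give methyl 6-methyl-3-(2-methylpropanoyl)-2-[1-(methylsulfanyl)ethyl]benzoate F7. Oxidation with H2O2 and catalytic Na2WO4 comes back to the route at 7.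

Further compounds
F1 | step 9 | 3,3-dibromo-1,5-dimethyl-8-(2-methylpropanoyl)-1H-2-benzothiopyran-4(3H)-one 2,2-dioxide | CC1c2c(C(=O)C(C)C)ccc(C)c2C(=O)C(Br)(Br)S1(=O)=O
F2 | step 9 | 2-bromo-3,7-dimethyl-4-(2-methylpropanoyl)-1H-inden-1-one | CC1=C(Br)C(=O)c2c(C)ccc(C(=O)C(C)C)c21
F3 | step 8 | sodium 1-[2-(methoxycarbonyl)-3-methyl-6-(2-methylpropanoyl)phenyl]ethane-1-sulfinate | CC(c1c(C(=O)C(C)C)ccc(C)c1C(=O)OC)S(=O)[O-].[Na+]
F4 | step 8 | 1-[3,8-dimethyl-5-(propan-2-yl)azulen-1-yl]-N,N-dimethylmethanamine | CN(C)Cc1cc(C)c2cc(C(C)C)ccc(C)c1-2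
F5 | step 8 | methyl 2-[1-({[3,8-dimethyl-5-(propan-2-yl)azulen-1-yl]methyl}sulfonyl)ethyl]-6-methyl-3-(2-methylpropanoyl)benzoate | CC(c1c(C(=O)C(C)C)ccc(C)c1C(=O)OC)S(=O)(=O)Cc1cc(C)c2cc(C(C)C)ccc(C)c1-2
F6 | step 5 | 6-methyl-3-(2-methylpropanoyl)-2-[1-(methylsulfanyl)ethyl]benzoic acid | CC(SC)c1c(C(=O)C(C)C)ccc(C)c1C(=O)O
F7 | step 5 | methyl 6-methyl-3-(2-methylpropanoyl)-2-[1-(methylsulfanyl)ethyl]benzoate | CC(SC)c1c(C(=O)C(C)C)ccc(C)c1C(=O)OC
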